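## The problem

The target is a 21-membered ansa-lactam (ring B). Its chain C1–C17 (C1 = amide carbonyl, C17 = benzylic CH2) bridges the meta positions C18 and C22 of an aminohydroquinone (ring A: C18 bears C17, C20 and C23 bear OH, C22 bears the amide N). In this numbering the SMILES reads 3R, 11R, 12R, 13S and 4E, 6E, 8E, 14Z.

The all-E triene C4–C9 starts directly at the allylic methoxy carbon C3. It is sensitive to acid (ionisation at C3), to light- or metal-induced E/Z scrambling and to oxidants, so it should appear late and from partners of fixed geometry. C3 is seven bonds from the next stereocentre and nothing in the chain can control it. The C11–C13 triad (11,12-anti, 12,13-syn, 11,13-anti diol) can be relayed internally: C12 and C13 in one aldol step, C11 from the C13 hydroxyl. C13 sits on the Z-trisubstituted alkene C14=C15, the less stable geometry, which must be made under kinetic control and then kept. The hydroquinone is air-sensitive and the nitrogen on C22, flanked by the C23 oxygen, is a weak nucleophile, so ring A must travel masked and a late acylation or lactamisation at N–C1 is unattractive.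

The feature that opens a different plan is the unit N–C1(=O)–C2H2–C3H(OMe)–C4H=C5H. A γ,δ-unsaturated anilide with a β-methoxy group is the retron of a Claisen rearrangement of an O-allyl N-aryl acetimidate. The nitrogen is then already on ring A, C1 and C2 come from an N-acetyl group, C3–C5 from a 3-methoxyallyl alcohol, and C3 inherits its configuration from a sacrificial carbinol at C5.

## Retrosynthesis

**37 ⇐ 35 ⇐ 34 (no skeletal bond cut).** Ring A is carried as its 20,23-dimethyl ether and the diol as two TBS ethers. Desilylation gives 35; oxidative demethylation to quinone 36 and reduction give 37. This keeps the air-sensitive hydroquinone out of every metal-mediated step. The forward oxidation must take the electron-rich arene, the most easily oxidised site, and spare the triene.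

**34 ⇐ 32 (cut C15–C16).** Ring B is opened at the sp2–sp3 bond beside the Z-alkene. The neighbouring cuts are worse: N–C1 needs a weak nucleophile, and a cut inside the triene leaves its geometry to the ring. 32 is acyclic, with a terminal styrene and a Z-vinyl bromide. Forward, hydroboration gives borane 33 and an intramolecular B-alkyl Suzuki coupling closes the ring. The hydroboration must take the terminal styrene and leave the conjugated internal alkenes; the coupling must retain the Z geometry.

**32 ⇐ 15 + 31 (cut C7–C8).** This sp2–sp2 cut divides the seco compound into halves of similar size. Both flanking alkenes are made beforehand by syn-hydrometalation of terminal alkynes, so the triene geometry is fixed by the partners. The forward coupling must choose the C–I bond of 31 over its hindered C–Br bond.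

**15 ⇐ 14 ⇐ 6 + 11 (key step; cut C2–C3, restore a C5–O bond).** Boronate 15 comes from enyne 14 by hydroboration. 14 is traced through silylated anilide 13 and imidate 12 to imidoyl chloride 6 and alcohol 11. Against an aldol cut at C2–C3, this cut needs no separate acid, no O-methylation and no acylation of the weak aniline. One rearrangement makes the C2–C3 bond, the anilide, the 4E alkene and C3. The precursors are an acetanilide derivative and a five-carbon alcohol with one stereocentre. The forward reaction must use the methoxyvinyl arm of 11, not the alkynyl arm, and must pass through a chair.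

**6 ⇐ 5 ⇐ 3 ⇐ 2 ⇐ 1 (C16 added by methylenation; functional-group changes).** The aldehyde of 1 becomes the C17=C16 styrene, the nitro group becomes the nitrogen (through aniline 4), and N-acetylation supplies C1 and C2. All ring-A substituents are already correctly placed in 1.

**11 ⇐ 8 + 9 (cut C5–C6); 8 ⇐ 7.** An enantioselective alkynylation of vinylogous formate 8 with alkyne 9 (through zinc reagent 10) sets the C5 carbinol by catalyst control. 8 comes from bis-acetal 7 in one step.

**31 ⇐ 29 ⇐ 28 ⇐ 27 ⇐ 26 ⇐ 23 + 24 (cut C10–C11; C11–O by reduction).** The E-vinyl iodide comes from the terminal alkyne of 29 via zirconium species 30. The anti-diol 27 comes from β-hydroxy ketone 26 by hydroxyl-directed reduction, so C11 is set from C13. 26 comes from Weinreb amide 23 and the propargyl anion 25 of silylpropyne 24.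

**23 ⇐ 22 ⇐ 19 + 20 (cut C12–C13); 19 ⇐ 18 ⇐ 16.** An auxiliary-controlled syn-aldol (boron enolate 21) sets C12 and C13 at once. Z-bromoenal 19 comes from propargyl alcohol 16 by anti-carbomagnesiation (through 17), bromination to 18 and oxidation, which fixes the Z geometry at the outset.

## Roads not taken

**Alternative 1:** The obvious route cuts the amide N–C1 and the central alkene C6=C7. Forward, (3R,4E)-3-methoxyhepta-4,6-dienoic acid A1 is made by a separate asymmetric acetate aldol and O-methylation, coupled to the ring-A aniline that already carries the eastern chain, and the bis-diene A2 is closed by ring-closing metathesis with a second-generation Grubbs catalyst. The chosen plan is better for three reasons: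
- A1 costs its own stereoselective sequence plus an acylation of a hindered, weakly nucleophilic aniline; the Claisen step gives amide, C2–C3 bond and C3 at once.
- In A2 the ruthenium carbene can also enter at the internal alkene of either diene, which leads to ring-contracted products, and the new C6=C7 geometry is left to the ring.
- The decisive step would sit at the very end on the most valuable material.

**Alternative 2:** Cut only N–C1, the biosynthetic closure, and lactamise seco amino acid A3 by activating the C1 acid towards the C22 amine. The amine is hindered and weakly nucleophilic. An activated β-methoxy acyl group can lose methanol by E1cB to a fully conjugated tetraenoyl system. The complete triene would have to survive the whole seco-acid synthesis, and C3 again needs its own construction.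

**Alternative 3:** Run the same Claisen rearrangement as a ring expansion: the 19-membered cyclic imidate A4 (ring through N=C1–O–C5) would give lactam 34 directly by a two-atom expansion. Three things speak against it:
- At C5 of A4 the in-ring dienyl arm is a second allyl unit that can enter the [3,3] shift and give a 17-membered isomer.
- A4 cannot be closed by palladium chemistry, because a doubly allylic imidate ionises to a π-allyl complex.
- A ring-closing imidoylation would need a free C5 alcohol beside an imidoyl chloride.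

The acyclic version uses an alkynyl arm that cannot compete and takes the risk on small molecules at the start.

Key step: step 7

Assumption: (R,R)-ProPhenol is taken to deliver the (S)-carbinol 11; if the sense of induction proves opposite, the (S,S)-ligand is used and nothing else changes.

## Steps

Step 1
Reactants: 1 2-hydroxy-5-methoxy-3-nitrobenzaldehyde
Product: 2 2,5-dimethoxy-3-nitrobenzaldehyde
Conditions: MeI, K2CO3, DMF, 50 °C
Reagents that add atoms: iodomethane, `CI`
Why: Williamson O-methylation of the acidic ortho-nitrophenol; aldehyde and nitro group are inert.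

Step 2
Reactants: 2 2,5-dimethoxy-3-nitrobenzaldehyde
Product: 3 1-ethenyl-2,5-dimethoxy-3-nitrobenzene
Conditions: Ph3PCH3Br, KOtBu, THF, 0 °C → rt
Reagents that add atoms: methyltriphenylphosphonium bromide, `C[P+](c1ccccc1)(c1ccccc1)c1ccccc1.[Br-]`
Why: Wittig methylenation of the aryl aldehyde installs C16; the nitro group tolerates the non-stabilised ylide at low temperature.

Step 3
Reactants: 3 1-ethenyl-2,5-dimethoxy-3-nitrobenzene
Product: 5 N-(3-ethenyl-2,5-dimethoxyphenyl)acetamide, via 3-ethenyl-2,5-dimethoxyaniline 4 (not isolated)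
Conditions: Fe, NH4Cl, EtOH/H2O, 75 °C; filtration; Ac2O, pyridine, CH2Cl2, rt
Reagents that add atoms: acetic anhydride, `CC(=O)OC(C)=O`
Why: Béchamp-type iron reduction takes the nitro group and leaves the styrene; N-acetylation of the aniline then supplies C1 and C2.

Step 4
Reactants: 5 N-(3-ethenyl-2,5-dimethoxyphenyl)acetamide
Product: 6 N-(3-ethenyl-2,5-dimethoxyphenyl)ethanimidoyl chloride
Conditions: (COCl)2, 2,6-lutidine, CH2Cl2, 0 °C; salts filtered from pentane, used crude
Reagents that add atoms: oxalyl chloride, `O=C(Cl)C(=O)Cl`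
Why: Amide-to-imidoyl chloride conversion (O-acylation by oxalyl chloride, chloride return, loss of CO and CO2); the hindered base only takes up HCl, and the moisture-sensitive product is used at once.

Step 5
Reactants: 7 1,1,3,3-tetramethoxypropane
Product: 8 (E)-3-methoxyprop-2-enal
Conditions: H2O (1 equiv), TsOH (cat.), 80 °C, MeOH distilled off; distillation
Reagents that add atoms: water, `O`
Why: Acid-catalysed hydrolysis of one acetal and β-elimination of methanol from the other give the vinylogous formate, whose E isomer is the thermodynamic one.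

Step 6
Reactants: 8 (E)-3-methoxyprop-2-enal; 9 ethynyltrimethylsilane
Product: 11 (1E,3S)-1-methoxy-5-(trimethylsilyl)pent-1-en-4-yn-3-ol, via alkynylzinc reagent 10 (not isolated)
Conditions: Me2Zn, (R,R)-ProPhenol (10 mol %), Ph3PO (20 mol %), toluene, 0 °C; pH 7 phosphate buffer; Et3N-deactivated silica
Reagents that add atoms: none
Why: Zinc–ProPhenol-catalysed enantioselective alkynylation of an unsaturated aldehyde; the chiral dinuclear zinc catalyst selects the aldehyde face and sets the sacrificial C5 carbinol. The non-acidic work-up keeps the acid-labile hydroxy enol ether intact.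

Step 7
Reactants: 6 N-(3-ethenyl-2,5-dimethoxyphenyl)ethanimidoyl chloride; 11 (1E,3S)-1-methoxy-5-(trimethylsilyl)pent-1-en-4-yn-3-ol
Product: 14 (3R,4E)-N-(3-ethenyl-2,5-dimethoxyphenyl)-3-methoxyhept-4-en-6-ynamide, via allyl imidate 12 (not isolated), via silylated enyne anilide 13 (not isolated)
Conditions: NaH, THF, −20 °C; 6, −20 → 0 °C; LiN(iPr)2, −78 °C → rt; then MeOH, K2CO3, rt
Reagents that add atoms: none
Why: The sodium alkoxide of 11 displaces chloride from 6 by addition–elimination to give the O-allyl N-aryl acetimidate 12; LiN(iPr)2 removes a proton from its C-methyl group to give the lithium aza-enolate, which undergoes a charge-accelerated [3,3] shift in which the future C2 bonds to the methoxy-bearing alkene terminus (future C3), the C5–O bond breaks and the imidate oxygen becomes the amide oxygen. The closest known reaction type is the Claisen rearrangement of aza-enolates of allyl N-arylimidates, with the ester-enolate Claisen rearrangement of glycal esters as precedent for bond formation at an alkoxy-bearing allyl terminus. No ring is closed; the step forms the C2–C3 bond, the anilide and the 4E alkene. C3 is controlled by the C5 carbinol of 11: in the chair transition state the alkynyl group is pseudo-equatorial, so the (S)-carbinol with the E enol ether transfers its chirality suprafacially to 3R and gives the E alkene. The step must select the methoxyvinyl arm over the propargyl arm (which would give an allene); the methoxy group stabilises the polar transition state at its own terminus and the Me3Si group shields the alkyne terminus. It must also favour C–C over N–C bond formation (the 1,3 O-to-N shift of neutral 12), which is secured by deprotonating 12 at −78 °C as soon as it is formed. Methanolysis of 13 then removes the alkynyl silyl group.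

Step 8
Reactants: 14 (3R,4E)-N-(3-ethenyl-2,5-dimethoxyphenyl)-3-methoxyhept-4-en-6-ynamide
Product: 15 (3R,4E,6E)-N-(3-ethenyl-2,5-dimethoxyphenyl)-3-methoxy-7-(4,4,5,5-tetramethyl-1,3,2-dioxaborolan-2-yl)hepta-4,6-dienamide
Conditions: HBpin (3 equiv), Cp2Zr(H)Cl (10 mol %), Et3N (10 mol %), CH2Cl2, 40 °C
Reagents that add atoms: pinacolborane, `[H]B1OC(C)(C)C(C)(C)O1`
Why: Zirconium-catalysed hydroboration of a terminal alkyne: syn addition with boron at the terminus gives the 6E alkenylboronate. Pinacolborane does not add to the styrene or the internal alkene without a catalyst for alkenes.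

Step 9
Reactants: 16 prop-2-yn-1-ol
Product: 18 (Z)-3-bromo-2-methylprop-2-en-1-ol, via alkenylmagnesium alkoxide 17 (not isolated)
Conditions: MeMgBr (2.5 equiv), CuI (10 mol %), THF, −10 °C → rt; BrCCl2CCl2Br, −30 → 0 °C
Reagents that add atoms: methylmagnesium bromide, `C[Mg]Br`; 1,2-dibromo-1,1,2,2-tetrachloroethane, `BrC(Cl)(Cl)C(Cl)(Cl)Br`
Why: Copper-catalysed, alkoxide-directed anti-carbomagnesiation puts the methyl group on C14 and magnesium on C15 cis to the CH2O group; electrophilic bromination with retention fixes the Z geometry.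

Step 10
Reactants: 18 (Z)-3-bromo-2-methylprop-2-en-1-ol
Product: 19 (Z)-3-bromo-2-methylprop-2-enal
Conditions: MnO2, CH2Cl2, rt, dark; filtered and used as a solution
Reagents that add atoms: none
Why: Neutral heterogeneous allylic oxidation; no acid, base or nucleophile is present that could isomerise the Z bromoenal.

Step 11
Reactants: 19 (Z)-3-bromo-2-methylprop-2-enal; 20 (4S)-4-benzyl-3-propanoyl-1,3-oxazolidin-2-one
Product: 22 (4S)-4-benzyl-3-[(2S,3S,4Z)-5-bromo-3-hydroxy-2,4-dimethylpent-4-enoyl]-1,3-oxazolidin-2-one, via dibutylboron Z-enolate 21 (not isolated)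
Conditions: 20, Bu2BOTf, iPr2NEt, CH2Cl2, −78 → 0 °C; 19, −78 → 0 °C; pH 7 buffer, MeOH, H2O2
Reagents that add atoms: none
Why: Evans syn-aldol: the Z boron enolate reacts through a Zimmerman–Traxler chair and the benzyl group of the auxiliary shields one enolate face. This sets C12 and C13 (target numbering) in the required 12,13-syn sense and absolute configuration.

Step 12
Reactants: 22 (4S)-4-benzyl-3-[(2S,3S,4Z)-5-bromo-3-hydroxy-2,4-dimethylpent-4-enoyl]-1,3-oxazolidin-2-one
Product: 23 (2S,3S,4Z)-5-bromo-3-hydroxy-N-methoxy-N,2,4-trimethylpent-4-enamide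
Conditions: MeNH(OMe)·HCl, AlMe3, THF, −20 → 0 °C; aq. KNa tartrate
Reagents that add atoms: N,O-dimethylhydroxylamine hydrochloride, `CNOC.Cl`
Why: Aluminium amide transamidation (Weinreb amide formation) at the exocyclic carbonyl, assisted by the free β-hydroxyl; the auxiliary is recovered and the α-centre is not enolised.

Step 13
Reactants: 23 (2S,3S,4Z)-5-bromo-3-hydroxy-N-methoxy-N,2,4-trimethylpent-4-enamide; 24 trimethyl(prop-1-yn-1-yl)silane
Product: 26 (5S,6S,7Z)-8-bromo-6-hydroxy-5,7-dimethyl-1-(trimethylsilyl)oct-7-en-1-yn-4-one, via propargyllithium reagent 25 (not isolated)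
Conditions: 24, n-BuLi, TMEDA, THF, −20 °C (3 equiv of 25); 23, −78 → −40 °C; cold pH 7 buffer
Reagents that add atoms: none
Why: Weinreb ketone synthesis with the silyl-propargyl anion (one equivalent is consumed by the hydroxyl). The chelated tetrahedral intermediate prevents over-addition and releases the β,γ-alkynyl ketone only in the cold neutral quench.

Step 14
Reactants: 26 (5S,6S,7Z)-8-bromo-6-hydroxy-5,7-dimethyl-1-(trimethylsilyl)oct-7-en-1-yn-4-one
Product: 27 (4R,5R,6S,7Z)-8-bromo-5,7-dimethyl-1-(trimethylsilyl)oct-7-en-1-yne-4,6-diol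
Conditions: Me4NBH(OAc)3, MeCN/AcOH, −30 °C
Reagents that add atoms: none
Why: Evans–Saksena reduction: the C13 hydroxyl binds the borohydride and delivers hydride intramolecularly through a chair, giving the 1,3-anti diol and setting C11 (R).

Step 15
Reactants: 27 (4R,5R,6S,7Z)-8-bromo-5,7-dimethyl-1-(trimethylsilyl)oct-7-en-1-yne-4,6-diol
Product: 28 (4R,5R,6S,7Z)-8-bromo-4,6-bis[(tert-butyldimethylsilyl)oxy]-5,7-dimethyl-1-(trimethylsilyl)oct-7-en-1-yne
Conditions: TBSOTf, 2,6-lutidine, CH2Cl2, −78 → 0 °C
Reagents that add atoms: tert-butyldimethylsilyl trifluoromethanesulfonate, `CC(C)(C)[Si](C)(C)OS(=O)(=O)C(F)(F)F`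
Why: Silylation of both secondary alcohols with the reactive triflate; TBS ethers survive the base, zirconium, boron and palladium steps that follow.

Step 16
Reactants: 28 (4R,5R,6S,7Z)-8-bromo-4,6-bis[(tert-butyldimethylsilyl)oxy]-5,7-dimethyl-1-(trimethylsilyl)oct-7-en-1-yne
Product: 29 (4R,5R,6S,7Z)-8-bromo-4,6-bis[(tert-butyldimethylsilyl)oxy]-5,7-dimethyloct-7-en-1-yne
Conditions: K2CO3, MeOH, rt
Reagents that add atoms: none
Why: Methoxide-mediated protodesilylation of the alkynyl C–Si bond; secondary TBS ethers and the vinyl bromide are stable to these conditions.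

Step 17
Reactants: 29 (4R,5R,6S,7Z)-8-bromo-4,6-bis[(tert-butyldimethylsilyl)oxy]-5,7-dimethyloct-7-en-1-yne
Product: 31 (1E,4R,5R,6S,7Z)-8-bromo-4,6-bis[(tert-butyldimethylsilyl)oxy]-1-iodo-5,7-dimethylocta-1,7-diene, via alkenylzirconocene chloride 30 (not isolated)
Conditions: Cp2Zr(H)Cl, THF, rt; I2, 0 °C
Reagents that add atoms: iodine, `II`
Why: Hydrozirconation of the terminal alkyne (syn addition, zirconium at the terminus) and iodinolysis with retention give the 8E vinyl iodide; the trisubstituted vinyl bromide does not react.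

Step 18
Reactants: 15 (3R,4E,6E)-dienylboronate; 31 (1E,7Z)-iodo bromo diene
Product: 32 (3R,4E,6E,8E,11R,12R,13S,14Z)-15-bromo-11,13-bis[(tert-butyldimethylsilyl)oxy]-N-(3-ethenyl-2,5-dimethoxyphenyl)-3-methoxy-12,14-dimethylpentadeca-4,6,8,14-tetraenamide
Conditions: Pd(PPh3)4 (5 mol %), TlOEt, THF/H2O 3:1, rt, dark
Reagents that add atoms: none
Why: Suzuki–Miyaura sp2–sp2 coupling with retention at both carbons gives the E,E,E-triene. At room temperature oxidative addition takes the unhindered C–I bond and leaves the trisubstituted C–Br bond.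

Step 19
Reactants: 32 seco bromide with terminal styrene
Product: 34 (5R,6E,8E,10E,13R,14R,15S,16Z)-13,15-bis[(tert-butyldimethylsilyl)oxy]-5,22,24-trimethoxy-14,16-dimethyl-2-azabicyclo[18.3.1]tetracosa-1(23),6,8,10,16,20(24),21-heptaen-3-one, via B-alkyl-9-BBN borane 33 (not isolated)
Conditions: 9-BBN, THF, 0 °C → rt; slow addition to Pd(dppf)Cl2 (20 mol %), AsPh3, Cs2CO3, DMF/THF/H2O, 50 °C, 1 mM
Reagents that add atoms: none
Why: B-alkyl Suzuki–Miyaura macrocyclisation: 9-BBN adds anti-Markovnikov to the terminal styrene far faster than to the conjugated internal alkenes, and the primary borane couples with the Z vinyl bromide with retention, closing ring B at C15–C16.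

Step 20
Reactants: 34 macrolactam bis-TBS ether
Product: 35 (5R,6E,8E,10E,13R,14R,15S,16Z)-13,15-dihydroxy-5,22,24-trimethoxy-14,16-dimethyl-2-azabicyclo[18.3.1]tetracosa-1(23),6,8,10,16,20(24),21-heptaen-3-one
Conditions: HF·pyridine, pyridine, THF, 0 °C → rt
Reagents that add atoms: none
Why: Fluoride-mediated cleavage of both silyl ethers; the pyridine buffer avoids ionisation of the allylic C3 methyl ether.

Step 21
Reactants: 35 macrolactam diol dimethyl ether
Product: 37 (5R,6E,8E,10E,13R,14R,15S,16Z)-13,15,22,24-tetrahydroxy-5-methoxy-14,16-dimethyl-2-azabicyclo[18.3.1]tetracosa-1(23),6,8,10,16,20(24),21-heptaen-3-one, via amidoquinone 36 (not isolated)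
Conditions: (NH4)2Ce(NO3)6, MeCN/H2O 4:1, 0 °C; then aq. Na2S2O4, EtOAc, rt, argon
Reagents that add atoms: water, `O`
Why: Oxidative demethylation of the para-dimethoxyarene (arene radical cation, ipso attack of water, loss of methanol) gives the quinone, since ring A is the most easily oxidised site. Dithionite then reduces it to the hydroquinone.

## Compound list

1 | 2-hydroxy-5-methoxy-3-nitrobenzaldehyde | `O=Cc1cc(OC)cc([N+](=O)[O-])c1O` | starting material
2 | 2,5-dimethoxy-3-nitrobenzaldehyde | `O=Cc1cc(OC)cc([N+](=O)[O-])c1OC` | intermediate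
3 | 1-ethenyl-2,5-dimethoxy-3-nitrobenzene | `C=Cc1cc(OC)cc([N+](=O)[O-])c1OC` | intermediate
4 | 3-ethenyl-2,5-dimethoxyaniline | `C=Cc1cc(OC)cc(N)c1OC` | intermediate
5 | N-(3-ethenyl-2,5-dimethoxyphenyl)acetamide | `CC(=O)Nc1cc(OC)cc(C=C)c1OC` | intermediate
6 | N-(3-ethenyl-2,5-dimethoxyphenyl)ethanimidoyl chloride | `CC(Cl)=Nc1cc(OC)cc(C=C)c1OC` | intermediate
7 | 1,1,3,3-tetramethoxypropane | `COC(OC)CC(OC)OC` | starting material
8 | (E)-3-methoxyprop-2-enal | `CO/C=C/C=O` | intermediate
9 | ethynyltrimethylsilane | `C#C[Si](C)(C)C` | starting material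
10 | methyl[(trimethylsilyl)ethynyl]zinc | `C[Zn]C#C[Si](C)(C)C` | intermediate
11 | (1E,3S)-1-methoxy-5-(trimethylsilyl)pent-1-en-4-yn-3-ol | `CO/C=C/[C@H](O)C#C[Si](C)(C)C` | intermediate
12 | (1E,3S)-1-methoxy-5-(trimethylsilyl)pent-1-en-4-yn-3-yl N-(3-ethenyl-2,5-dimethoxyphenyl)ethanimidate | `CC(O[C@@H](/C=C/OC)C#C[Si](C)(C)C)=Nc1cc(OC)cc(C=C)c1OC` | intermediate
13 | (3R,4E)-N-(3-ethenyl-2,5-dimethoxyphenyl)-3-methoxy-7-(trimethylsilyl)hept-4-en-6-ynamide | `CO[C@H](CC(=O)Nc1cc(OC)cc(C=C)c1OC)/C=C/C#C[Si](C)(C)C` | intermediate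
14 | (3R,4E)-N-(3-ethenyl-2,5-dimethoxyphenyl)-3-methoxyhept-4-en-6-ynamide | `CO[C@H](CC(=O)Nc1cc(OC)cc(C=C)c1OC)/C=C/C#C` | intermediate
15 | (3R,4E,6E)-N-(3-ethenyl-2,5-dimethoxyphenyl)-3-methoxy-7-(4,4,5,5-tetramethyl-1,3,2-dioxaborolan-2-yl)hepta-4,6-dienamide | `CO[C@H](CC(=O)Nc1cc(OC)cc(C=C)c1OC)/C=C/C=C/B1OC(C)(C)C(C)(C)O1` | intermediate
16 | prop-2-yn-1-ol | `C#CCO` | starting material
17 | bromomagnesium (Z)-3-(bromomagnesio)-2-methylprop-2-en-1-olate | `Br[Mg]OC/C(C)=C\[Mg]Br` | intermediate
18 | (Z)-3-bromo-2-methylprop-2-en-1-ol | `OC/C(C)=C\Br` | intermediate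
19 | (Z)-3-bromo-2-methylprop-2-enal | `O=C/C(C)=C\Br` | intermediate
20 | (4S)-4-benzyl-3-propanoyl-1,3-oxazolidin-2-one | `CCC(=O)N1[C@@H](Cc2ccccc2)COC1=O` | starting material
21 | dibutylboron (Z)-enolate of 20 | `CCCCB(CCCC)O/C(=C\C)N1[C@@H](Cc2ccccc2)COC1=O` | intermediate
22 | (4S)-4-benzyl-3-[(2S,3S,4Z)-5-bromo-3-hydroxy-2,4-dimethylpent-4-enoyl]-1,3-oxazolidin-2-one | `O=C(N1[C@@H](Cc2ccccc2)COC1=O)[C@@H](C)[C@H](O)/C(C)=C\Br` | intermediate
23 | (2S,3S,4Z)-5-bromo-3-hydroxy-N-methoxy-N,2,4-trimethylpent-4-enamide | `CON(C)C(=O)[C@@H](C)[C@H](O)/C(C)=C\Br` | intermediate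
24 | trimethyl(prop-1-yn-1-yl)silane | `CC#C[Si](C)(C)C` | starting material
25 | [3-(trimethylsilyl)prop-2-yn-1-yl]lithium | `[Li]CC#C[Si](C)(C)C` | intermediate
26 | (5S,6S,7Z)-8-bromo-6-hydroxy-5,7-dimethyl-1-(trimethylsilyl)oct-7-en-1-yn-4-one | `C[Si](C)(C)C#CCC(=O)[C@@H](C)[C@H](O)/C(C)=C\Br` | intermediate
27 | (4R,5R,6S,7Z)-8-bromo-5,7-dimethyl-1-(trimethylsilyl)oct-7-en-1-yne-4,6-diol | `C[Si](C)(C)C#CC[C@@H](O)[C@@H](C)[C@H](O)/C(C)=C\Br` | intermediate
28 | (4R,5R,6S,7Z)-8-bromo-4,6-bis[(tert-butyldimethylsilyl)oxy]-5,7-dimethyl-1-(trimethylsilyl)oct-7-en-1-yne | `C[Si](C)(C)C#CC[C@@H](O[Si](C)(C)C(C)(C)C)[C@@H](C)[C@H](O[Si](C)(C)C(C)(C)C)/C(C)=C\Br` | intermediate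
29 | (4R,5R,6S,7Z)-8-bromo-4,6-bis[(tert-butyldimethylsilyl)oxy]-5,7-dimethyloct-7-en-1-yne | `C#CC[C@@H](O[Si](C)(C)C(C)(C)C)[C@@H](C)[C@H](O[Si](C)(C)C(C)(C)C)/C(C)=C\Br` | intermediate
30 | chlorobis(cyclopentadienyl)[(1E,4R,5R,6S,7Z)-8-bromo-4,6-bis(tert-butyldimethylsilyloxy)-5,7-dimethylocta-1,7-dien-1-yl]zirconium (cyclopentadienyl rings drawn sigma-bonded) | `Cl[Zr](/C=C/C[C@@H](O[Si](C)(C)C(C)(C)C)[C@@H](C)[C@H](O[Si](C)(C)C(C)(C)C)/C(C)=C\Br)(C1C=CC=C1)C1C=CC=C1` | intermediate
31 | (1E,4R,5R,6S,7Z)-8-bromo-4,6-bis[(tert-butyldimethylsilyl)oxy]-1-iodo-5,7-dimethylocta-1,7-diene | `I/C=C/C[C@@H](O[Si](C)(C)C(C)(C)C)[C@@H](C)[C@H](O[Si](C)(C)C(C)(C)C)/C(C)=C\Br` | intermediate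
32 | (3R,4E,6E,8E,11R,12R,13S,14Z)-15-bromo-11,13-bis[(tert-butyldimethylsilyl)oxy]-N-(3-ethenyl-2,5-dimethoxyphenyl)-3-methoxy-12,14-dimethylpentadeca-4,6,8,14-tetraenamide | `CO[C@H](CC(=O)Nc1cc(OC)cc(C=C)c1OC)/C=C/C=C/C=C/C[C@@H](O[Si](C)(C)C(C)(C)C)[C@@H](C)[C@H](O[Si](C)(C)C(C)(C)C)/C(C)=C\Br` | intermediate
33 | analogue of 32 with 2-(9-borabicyclo[3.3.1]nonan-9-yl)ethyl in place of ethenyl | `CO[C@H](CC(=O)Nc1cc(OC)cc(CCB2C3CCCC2CCC3)c1OC)/C=C/C=C/C=C/C[C@@H](O[Si](C)(C)C(C)(C)C)[C@@H](C)[C@H](O[Si](C)(C)C(C)(C)C)/C(C)=C\Br` | intermediate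
34 | (5R,6E,8E,10E,13R,14R,15S,16Z)-13,15-bis[(tert-butyldimethylsilyl)oxy]-5,22,24-trimethoxy-14,16-dimethyl-2-azabicyclo[18.3.1]tetracosa-1(23),6,8,10,16,20(24),21-heptaen-3-one | `CO[C@H]1/C=C/C=C/C=C/C[C@@H](O[Si](C)(C)C(C)(C)C)[C@@H](C)[C@H](O[Si](C)(C)C(C)(C)C)/C(C)=C\CCc2cc(OC)cc(c2OC)NC(=O)C1` | intermediate
35 | (5R,6E,8E,10E,13R,14R,15S,16Z)-13,15-dihydroxy-5,22,24-trimethoxy-14,16-dimethyl-2-azabicyclo[18.3.1]tetracosa-1(23),6,8,10,16,20(24),21-heptaen-3-one | `CO[C@H]1/C=C/C=C/C=C/C[C@@H](O)[C@@H](C)[C@H](O)/C(C)=C\CCc2cc(OC)cc(c2OC)NC(=O)C1` | intermediate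
36 | (5R,6E,8E,10E,13R,14R,15S,16Z)-13,15-dihydroxy-5-methoxy-14,16-dimethyl-2-azabicyclo[18.3.1]tetracosa-1(23),6,8,10,16,20-hexaene-3,22,24-trione | `CO[C@H]1/C=C/C=C/C=C/C[C@@H](O)[C@@H](C)[C@H](O)/C(C)=C\CCC2=CC(=O)C=C(NC(=O)C1)C2=O` | intermediate
37 | (5R,6E,8E,10E,13R,14R,15S,16Z)-13,15,22,24-tetrahydroxy-5-methoxy-14,16-dimethyl-2-azabicyclo[18.3.1]tetracosa-1(23),6,8,10,16,20(24),21-heptaen-3-one | `CO[C@H]1/C=C/C=C/C=C/C[C@@H](O)[C@@H](C)[C@H](O)/C(C)=C\CCc2cc(O)cc(c2O)NC(=O)C1` | target

## Step count and least certain steps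

Total: 21 steps (steps 1–4 to 6, steps 5–6 to 11, steps 7–8 to 15, steps 9–17 to 31, steps 18–21 to 37). Longest linear sequence: 13 steps, from 16 through steps 9–21.

**Step 7 (key step).** The most likely failure is ionisation or a 1,3 O-to-N allyl shift of the doubly activated imidate 12 before it is deprotonated, which would erase the C5-to-C3 relay. Partial loss of E selectivity is also possible, because the alkynyl group has only a modest equatorial preference.
Fallback: the same chirality transfer by an Ireland–Claisen rearrangement, with amide formation as a separate step. It sets out from 11 and from aniline 4, isolated after the iron reduction of 3.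
- Acetylation of 11 (Ac2O, pyridine, DMAP) gives (1E,3S)-1-methoxy-5-(trimethylsilyl)pent-1-en-4-yn-3-yl acetate F1.
- LiN(iPr)2 and Me3SiCl/Et3N at −78 °C give the trimethylsilyl ketene acetal F2, which rearranges on warming to the silyl ester F3.
- Aqueous work-up gives (3R,4E)-3-methoxy-7-(trimethylsilyl)hept-4-en-6-ynoic acid F4.
- The acid chloride of F4 (1-chloro-N,N,2-trimethylpropenylamine) acylates 4 in pyridine to give 13, where the route is rejoined before the methanolysis to 14.

**Step 6.** Enantioinduction may be insufficient, because the vinylogous-formate aldehyde is a sluggish electrophile and a background addition can compete. Acid-triggered allylic transposition of 11 to an enal during isolation is the second hazard.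
Fallback: racemic addition, oxidation and reagent-controlled reduction, setting out from 8 and 9 and returning at 11.
- The lithium acetylide of 9 adds to 8 to give racemic (E)-1-methoxy-5-(trimethylsilyl)pent-1-en-4-yn-3-ol F5.
- MnO2 gives (E)-1-methoxy-5-(trimethylsilyl)pent-1-en-4-yn-3-one F6.
- Midland reduction with (S)-Alpine-Borane, which treats the alkynyl group as the small substituent, gives 11.

**Step 19.** Hydroboration may not stay at the styrene if 9-BBN also attacks the triene, and intermolecular coupling may outrun ring closure.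
Fallback: the ring is closed at C7–C8 instead, so no borane ever meets the triene. It sets out from 13 (isolated before methanolysis) and 29, and returns at 34.
- 9-BBN converts the styrene of 13 into the B-alkyl borane F7.
- Coupling of F7 with the vinyl bromide of 29 (Pd(dppf)Cl2, Cs2CO3) gives the ene-diyne F8.
- Cp2Zr(H)Cl then I2 on the free terminal alkyne gives the vinyl iodide F9.
- K2CO3/MeOH gives the terminal enyne F10.
- HBpin with catalytic Cp2Zr(H)Cl gives the dienylboronate F11.
- Pd(PPh3)4/TlOEt at high dilution closes ring B by intramolecular Suzuki–Miyaura coupling to 34.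

**Step 13.** The β,γ-alkynyl ketone may isomerise to the conjugated allenyl ketone when the tetrahedral intermediate collapses, or 25 may attack through its allenyl terminus.
Fallback: C8–C10 is introduced as an allyl group and the polarity of the C7–C8 coupling is inverted. It sets out from 23 and 14 and returns at 32.
- Allylmagnesium bromide adds to 23 to give the allyl ketone F12.
- Me4NBH(OAc)3 gives the anti-diol F13.
- TBSOTf gives the bis-silyl ether F14.
- Cross-metathesis with vinylboronic acid pinacol ester (second-generation Hoveyda–Grubbs catalyst) gives the E-alkenylboronate F15.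
- Cp2Zr(H)Cl then I2 on 14 gives the dienyl iodide F16.
- Suzuki–Miyaura coupling of F15 with a slight excess of F16 gives 32.

## Further compounds

F1 | step 7 | (1E,3S)-1-methoxy-5-(trimethylsilyl)pent-1-en-4-yn-3-yl acetate | `CC(=O)O[C@@H](/C=C/OC)C#C[Si](C)(C)C`
F2 | step 7 | trimethylsilyl ketene acetal of F1 | `C=C(O[Si](C)(C)C)O[C@@H](/C=C/OC)C#C[Si](C)(C)C`
F3 | step 7 | trimethylsilyl (3R,4E)-3-methoxy-7-(trimethylsilyl)hept-4-en-6-ynoate | `CO[C@H](CC(=O)O[Si](C)(C)C)/C=C/C#C[Si](C)(C)C`
F4 | step 7 | (3R,4E)-3-methoxy-7-(trimethylsilyl)hept-4-en-6-ynoic acid | `CO[C@H](CC(=O)O)/C=C/C#C[Si](C)(C)C`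
F5 | step 6 | racemic (E)-1-methoxy-5-(trimethylsilyl)pent-1-en-4-yn-3-ol | `CO/C=C/C(O)C#C[Si](C)(C)C`
F6 | step 6 | (E)-1-methoxy-5-(trimethylsilyl)pent-1-en-4-yn-3-one | `CO/C=C/C(=O)C#C[Si](C)(C)C`
F7 | step 19 | analogue of 13 with 2-(9-borabicyclo[3.3.1]nonan-9-yl)ethyl in place of ethenyl | `CO[C@H](CC(=O)Nc1cc(OC)cc(CCB2C3CCCC2CCC3)c1OC)/C=C/C#C[Si](C)(C)C`
F8 | step 19 | coupled seco ene-diyne (silylated enyne in the west, terminal alkyne in the east) | `C#CC[C@@H](O[Si](C)(C)C(C)(C)C)[C@@H](C)[C@H](O[Si](C)(C)C(C)(C)C)/C(C)=C\CCc1cc(OC)cc(NC(=O)C[C@@H](OC)/C=C/C#C[Si](C)(C)C)c1OC`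
F9 | step 19 | E vinyl iodide of F8 | `I/C=C/C[C@@H](O[Si](C)(C)C(C)(C)C)[C@@H](C)[C@H](O[Si](C)(C)C(C)(C)C)/C(C)=C\CCc1cc(OC)cc(NC(=O)C[C@@H](OC)/C=C/C#C[Si](C)(C)C)c1OC`
F10 | step 19 | desilylated terminal enyne of F9 | `I/C=C/C[C@@H](O[Si](C)(C)C(C)(C)C)[C@@H](C)[C@H](O[Si](C)(C)C(C)(C)C)/C(C)=C\CCc1cc(OC)cc(NC(=O)C[C@@H](OC)/C=C/C#C)c1OC`
F11 | step 19 | (E,E)-dienylboronate vinyl iodide | `I/C=C/C[C@@H](O[Si](C)(C)C(C)(C)C)[C@@H](C)[C@H](O[Si](C)(C)C(C)(C)C)/C(C)=C\CCc1cc(OC)cc(NC(=O)C[C@@H](OC)/C=C/C=C/B2OC(C)(C)C(C)(C)O2)c1OC`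
F12 | step 13 | (5S,6S,7Z)-8-bromo-6-hydroxy-5,7-dimethylocta-1,7-dien-4-one | `C=CCC(=O)[C@@H](C)[C@H](O)/C(C)=C\Br`
F13 | step 13 | (4R,5R,6S,7Z)-8-bromo-5,7-dimethylocta-1,7-diene-4,6-diol | `C=CC[C@@H](O)[C@@H](C)[C@H](O)/C(C)=C\Br`
F14 | step 13 | (4R,5R,6S,7Z)-8-bromo-4,6-bis[(tert-butyldimethylsilyl)oxy]-5,7-dimethylocta-1,7-diene | `C=CC[C@@H](O[Si](C)(C)C(C)(C)C)[C@@H](C)[C@H](O[Si](C)(C)C(C)(C)C)/C(C)=C\Br`
F15 | step 13 | 2-[(1E,4R,5R,6S,7Z)-8-bromo-4,6-bis(tert-butyldimethylsilyloxy)-5,7-dimethylocta-1,7-dien-1-yl]-4,4,5,5-tetramethyl-1,3,2-dioxaborolane | `CC1(C)OB(/C=C/C[C@@H](O[Si](C)(C)C(C)(C)C)[C@@H](C)[C@H](O[Si](C)(C)C(C)(C)C)/C(C)=C\Br)OC1(C)C`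
F16 | step 13 | (3R,4E,6E)-N-(3-ethenyl-2,5-dimethoxyphenyl)-7-iodo-3-methoxyhepta-4,6-dienamide | `CO[C@H](CC(=O)Nc1cc(OC)cc(C=C)c1OC)/C=C/C=C/I`
A1 | alternative 1 | (3R,4E)-3-methoxyhepta-4,6-dienoic acid | `CO[C@H](CC(=O)O)/C=C/C=C`
A2 | alternative 1 | bis-diene seco amide for ring-closing metathesis at C6=C7 | `C=C/C=C/C[C@@H](O[Si](C)(C)C(C)(C)C)[C@@H](C)[C@H](O[Si](C)(C)C(C)(C)C)/C(C)=C\CCc1cc(OC)cc(NC(=O)C[C@@H](OC)/C=C/C=C)c1OC`
A3 | alternative 2 | seco amino acid for macrolactamisation | `CO[C@H](CC(=O)O)/C=C/C=C/C=C/C[C@@H](O[Si](C)(C)C(C)(C)C)[C@@H](C)[C@H](O[Si](C)(C)C(C)(C)C)/C(C)=C\CCc1cc(OC)cc(N)c1OC`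
A4 | alternative 3 | 19-membered cyclic imidate with exocyclic (E)-2-methoxyethenyl group at C5 | `CO/C=C/[C@H]1/C=C/C=C/C[C@@H](O[Si](C)(C)C(C)(C)C)[C@@H](C)[C@H](O[Si](C)(C)C(C)(C)C)/C(C)=C\CCc2cc(OC)cc(c2OC)N=C(C)O1`
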